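Atom labels: the eleven-membered perimeter runs C1 (tigloyloxy), C2, C3 (senecioyloxy), C4 (methyl), C5, C6 (ketone), C7, C8 (methyl, C7=C8), C9, C10, C11 (gem-dimethyl) and back to C1; C4–C9 and C5–C10 are the two transannular bonds.
Enabling feature: the cyclobutane C4–C5–C10–C9 is bridged from C5 to C9 by C6–C7–C8 (a bicyclo[3.1.1]heptane) and its C10 bears only H and C11. C10 can therefore come from a ketene carbonyl, C9 from the ketene α-carbon, and C4(Me)–C5 from a trisubstituted alkene held three atoms from C9.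
Cuts, in order: both ester C–O bonds; C10–C11 (aldol, after putting O back on C10 and a ketone at C1); C5–C10 and C4–C9 together (ketene–alkene [2+2]); then C6–C7 and C2–C3 (two aldol-type unions). This leaves five C5 building blocks.
Forward: C2–C3 and then C6–C7 join the open farnesoate-type chain; step 14 closes the cyclobutanone and the six-membered ring in one event; step 17 closes the seven-membered ring; C10–OH is then removed and the C6 carbinol becomes the enone.
Stereochemistry: C3 and C6 come from two catalyst-controlled aldol additions. The C6 silyloxy centre (temporary, later the ketone) and the E alkene dictate C4, C5 and C9. The cage dictates C10. C1 comes from a hydride relay from the C3 oxygen, which also installs the senecioate.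
Key step: step 14

Assumption: the (R,R) form of the bisphosphoramide used with SiCl4 is taken to leave the Re face of a bound conjugated aldehyde open, in line with its reported additions; if the sense were the reverse, the ligand antipodes of steps 3 and 10 would be exchanged.
Remark: every compound between the Luche reduction and the oxidation of C1 is carried as both C1 epimers; that centre is erased before it matters.

Step 1
Reactants: 1 prenyl acetate (3-methylbut-2-en-1-yl acetate)
Product: 2 (2E)-4-acetoxy-2-methylbut-2-enal (C3 aldehyde; C4 and its methyl; C5; C6 as acetate)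
Conditions: SeO2 (1.1 equiv), 1,4-dioxane, 80 °C
Reagents that add atoms: selenium dioxide, O=[Se]=O
Why: Riley allylic oxidation (ene reaction, then [2,3]-sigmatropic shift) oxidises the methyl group trans to the acetoxymethyl chain, so the E geometry needed later (C4 methyl cis to C6) is present from the start.

Step 2
Reactants: 3 3-methylbut-3-en-2-one
Product: 4 3-methyl-2-(trimethylsilyloxy)buta-1,3-diene
Conditions: Me3SiOSO2CF3, Et3N, Et2O, 0 °C
Reagents that add atoms: trimethylsilyl triflate, C[Si](C)(C)OS(=O)(=O)C(F)(F)F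
Why: Soft enolisation and O-silylation of a ketone whose only enolisable position is the acetyl methyl (future C2), so one silyl enol ether can form.

Step 3
Reactants: 2 (2E)-4-acetoxy-2-methylbut-2-enal; 4 3-methyl-2-(trimethylsilyloxy)buta-1,3-diene
Product: 6 (2E,4R)-4-hydroxy-3,7-dimethyl-6-oxoocta-2,7-dien-1-yl acetate (route C3 = R), via trichlorosilyl aldolate 5 (not isolated)
Conditions: SiCl4 (1.5 equiv), (R,R)-N,N'-(pentane-1,5-diyl)bis[N-methyl-3,5-dimethyl-3,5-dihydro-4H-dinaphtho[2,1-d:1',2'-f][1,3,2]diazaphosphepin-4-amine 4-oxide] (5 mol %), iPr2NEt (0.2 equiv), CH2Cl2, −78 °C; aq. NaHCO3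
Reagents that add atoms: none
Why: Mukaiyama aldol addition of a methyl ketone silyl enol ether to a conjugated aldehyde under a Lewis-base-activated chiral silicon cation, which sends C2 to the Re face of C3 and sets 3R, while the trisubstituted C4=C5 bond is too poor a dienophile to divert diene 4 into a Diels–Alder reaction.

Step 4
Reactants: 6 (2E,4R)-4-hydroxy-3,7-dimethyl-6-oxoocta-2,7-dien-1-yl acetate
Product: 7 (2E,4R)-4-(tert-butyldimethylsilyloxy)-3,7-dimethyl-6-oxoocta-2,7-dien-1-yl acetate
Conditions: tBuMe2SiOSO2CF3, 2,6-lutidine, CH2Cl2, −78 °C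
Reagents that add atoms: tert-butyldimethylsilyl triflate, CC(C)(C)[Si](C)(C)OS(=O)(=O)C(F)(F)F
Why: Silylation of a β-hydroxy ketone with a silyl triflate and a hindered pyridine is fast at low temperature and avoids retro-aldol cleavage and elimination.

Step 5
Reactants: 7 (2E,4R)-4-(tert-butyldimethylsilyloxy)-3,7-dimethyl-6-oxoocta-2,7-dien-1-yl acetate
Product: 8 (2E,4R)-4-(tert-butyldimethylsilyloxy)-6-hydroxy-3,7-dimethylocta-2,7-dien-1-yl acetate (both epimers at the new carbinol C1)
Conditions: NaBH4, CeCl3·7H2O, MeOH, −78 °C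
Reagents that add atoms: none
Why: Luche reduction gives 1,2-reduction of the isopropenyl ketone and spares the acetate; it parks C1 at the alcohol level so that no β-silyloxy ketone or Michael acceptor has to face methoxide, tin hydroxide or hot amine later, and the uncontrolled C1 centre is erased in step 16.

Step 6
Reactants: 8 (2E,4R)-4-(tert-butyldimethylsilyloxy)-6-hydroxy-3,7-dimethylocta-2,7-dien-1-yl acetate
Product: 9 (2E,4R)-4-(tert-butyldimethylsilyloxy)-3,7-dimethyl-6-(triethylsilyloxy)octa-2,7-dien-1-yl acetate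
Conditions: Et3SiCl, imidazole, CH2Cl2, 0 °C
Reagents that add atoms: chlorotriethylsilane, CC[Si](Cl)(CC)CC
Why: Standard silylation that puts the most labile of the three silyl groups on the oxygen that must be freed first.

Step 7
Reactants: 9 (2E,4R)-4-(tert-butyldimethylsilyloxy)-3,7-dimethyl-6-(triethylsilyloxy)octa-2,7-dien-1-yl acetate
Product: 10 (2E,4R)-4-(tert-butyldimethylsilyloxy)-3,7-dimethyl-6-(triethylsilyloxy)octa-2,7-dien-1-ol
Conditions: K2CO3 (0.2 equiv), MeOH, 0 °C
Reagents that add atoms: none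
Why: Base-catalysed transesterification removes a primary allylic acetate under conditions that both secondary silyl ethers tolerate.

Step 8
Reactants: 10 (2E,4R)-4-(tert-butyldimethylsilyloxy)-3,7-dimethyl-6-(triethylsilyloxy)octa-2,7-dien-1-ol
Product: 11 (2E,4R)-4-(tert-butyldimethylsilyloxy)-3,7-dimethyl-6-(triethylsilyloxy)octa-2,7-dienal (C6 aldehyde)
Conditions: MnO2, CH2Cl2, rt
Reagents that add atoms: none
Why: Allylic alcohol oxidation with MnO2 stops at the enal and leaves the E alkene geometry untouched.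

Step 9
Reactants: 12 methyl 3-methylbut-2-enoate
Product: 14 1-(tert-butyldimethylsilyloxy)-1-methoxy-3-methylbuta-1,3-diene, via lithium dienolate 13 (not isolated)
Conditions: LiN(iPr)2, THF, −78 °C; then tBuMe2SiCl, DMPU, −78 °C to rt
Reagents that add atoms: tert-butyldimethylsilyl chloride, CC(C)(C)[Si](C)(C)Cl
Why: γ-Deprotonation of the senecioate and O-silylation of the extended enolate give the silyl dienol ether that supplies C7, C8 with its methyl, C9 and C10.

Step 10
Reactants: 11 (2E,4R)-4-(tert-butyldimethylsilyloxy)-3,7-dimethyl-6-(triethylsilyloxy)octa-2,7-dienal; 14 1-(tert-butyldimethylsilyloxy)-1-methoxy-3-methylbuta-1,3-diene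
Product: 16 methyl (2E,5S,6E,8R)-8-(tert-butyldimethylsilyloxy)-5-hydroxy-3,7,11-trimethyl-10-(triethylsilyloxy)dodeca-2,6,11-trienoate (route C6 = S; C3 = R), via trichlorosilyl ether 15 (not isolated)
Conditions: SiCl4 (1.2 equiv), (S,S)-N,N'-(pentane-1,5-diyl)bis[N-methyl-3,5-dimethyl-3,5-dihydro-4H-dinaphtho[2,1-d:1',2'-f][1,3,2]diazaphosphepin-4-amine 4-oxide] (5 mol %), iPr2NEt (0.2 equiv), CH2Cl2, −78 °C; aq. NaHCO3
Reagents that add atoms: none
Why: Vinylogous Mukaiyama aldol addition in which the dienol ether reacts only at its γ-carbon (C7) and the mirror-image ligand sends it to the Si face of C6, so 6S is set by the catalyst independently of remote C3, and any minor C3 enantiomer from step 3 becomes a separable diastereomer here.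

Step 11
Reactants: 16 methyl (2E,5S,6E,8R)-8-(tert-butyldimethylsilyloxy)-5-hydroxy-3,7,11-trimethyl-10-(triethylsilyloxy)dodeca-2,6,11-trienoate
Product: 17 methyl (2E,5S,6E,8R)-8-(tert-butyldimethylsilyloxy)-5-(tert-butyldiphenylsilyloxy)-3,7,11-trimethyl-10-(triethylsilyloxy)dodeca-2,6,11-trienoate
Conditions: tBuPh2SiCl, imidazole, 4-dimethylaminopyridine (0.1 equiv), DMF, rt
Reagents that add atoms: tert-butyldiphenylsilyl chloride, CC(C)(C)[Si](Cl)(c1ccccc1)c1ccccc1
Why: Standard silylation with the most robust of the three silyl groups, which must outlast the other two and whose bulk raises the cost of the unwanted cycloaddition face.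

Step 12
Reactants: 17 methyl (2E,5S,6E,8R)-8-(tert-butyldimethylsilyloxy)-5-(tert-butyldiphenylsilyloxy)-3,7,11-trimethyl-10-(triethylsilyloxy)dodeca-2,6,11-trienoate
Product: 19 the corresponding (2E,5S,6E,8R)-trienoic acid, via trimethylstannyl ester 18 (not isolated)
Conditions: Me3SnOH (5 equiv), 1,2-dichloroethane, 80 °C; cold 0.1 M HCl wash
Reagents that add atoms: trimethyltin hydroxide, C[Sn](C)(C)O
Why: Tin hydroxide cleaves the methyl ester by acyl substitution under near-neutral conditions, which spares the three silyl ethers and avoids vinylogous elimination of the C6 silyloxy group.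

Step 13
Reactants: 19 (2E,5S,6E,8R)-8-(tert-butyldimethylsilyloxy)-5-(tert-butyldiphenylsilyloxy)-3,7,11-trimethyl-10-(triethylsilyloxy)dodeca-2,6,11-trienoic acid
Product: 20 the corresponding (2E,5S,6E,8R)-trienoyl chloride (C10 = COCl)
Conditions: 1-chloro-N,N,2-trimethylprop-1-en-1-amine (1.2 equiv), CH2Cl2, 0 °C to rt; solvent changed to toluene
Reagents that add atoms: 1-chloro-N,N,2-trimethylprop-1-en-1-amine, CC(C)=C(Cl)N(C)C
Why: The α-chloroenamine turns the acid into its chloride without releasing HCl, so the acid-labile triethylsilyl ether survives.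

Step 14
Reactants: 20 (2E,5S,6E,8R)-8-(tert-butyldimethylsilyloxy)-5-(tert-butyldiphenylsilyloxy)-3,7,11-trimethyl-10-(triethylsilyloxy)dodeca-2,6,11-trienoyl chloride
Product: 22 4-(tert-butyldiphenylsilyloxy)-7-methyl-2-methylidene-7-[(1R)-1-(tert-butyldimethylsilyloxy)-4-methyl-3-(triethylsilyloxy)pent-4-en-1-yl]bicyclo[3.1.1]heptan-6-one (bicycle positions 1/2/3/4/5/6/7 = C9/C8/C7/C6/C5/C10/C4; C4 methyl syn to the C6–C8 bridge; side chain syn to the C10 carbonyl; C6 oxygen on the C10 side), via vinylketene 21 (not isolated)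
Conditions: Et3N (5 equiv), toluene, reflux; 20 added by syringe pump over 8 h, final 0.005 M
Reagents that add atoms: none
Why: Triethylamine removes HCl from 20 through a γ-proton of the exposed C8 methyl group and gives vinylketene 21, whose electrophilic C10 bonds ahead of C9 in a concerted but asynchronous [2+2] addition across C5=C4; the closest known reaction is the thermal cyclisation of geranoyl- and farnesoyl-type chlorides to 2-methylenebicyclo[3.1.1]heptan-6-ones, which is why 22 carries an exocyclic C8 methylene and the ring alkene C7=C8 is made only in step 24. The cyclobutanone (C10, C5, C4, C9) closes by the [2+2] event itself, and the six-membered ring (C5–C6–C7–C8–C9–C10) closes with it in the crossed, 1,3-bridging mode because the three-atom tether C6–C7–C8 links C9 to C5. The step needs crossed rather than fused regiochemistry, and alkene polarisation secures it: C10 attacks the CH terminus C5 so that positive charge builds at tertiary C4. C4 and C5 follow from suprafacial addition to the E alkene (C4 methyl cis to C6, hence syn to the C6–C8 bridge, and C3 syn to C10), and C9 follows from the tether, which can span one face only. Facial selectivity comes from C6: allylic 1,3-strain with the cis C4 methyl keeps C6–H beside that methyl and the silyloxy group near the alkene plane, so C7 delivers the ketene to a single face, and on that face C3 can turn its bulky silyloxy group away from the ketene with C3–H next to the C4 methyl. The distal isopropenyl group is out of reach of the tether, and slow addition at high dilution holds back ketene dimerisation.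

Step 15
Reactants: 22 the bicyclic ketone of step 14
Product: 23 the same bicyclic ketone with a free allylic C1 hydroxyl (C3 OTBS and C6 OTBDPS kept)
Conditions: AcOH–THF–H2O (3:1:1), rt
Reagents that add atoms: none
Why: Graded silyl lability: the triethylsilyl ether on an unhindered allylic carbinol hydrolyses in aqueous acetic acid, whereas the two tert-butyl-substituted silyl ethers, the cyclobutanone and the exocyclic alkene persist.

Step 16
Reactants: 23 bicyclic ketone with free C1 hydroxyl
Product: 24 bicyclic keto-enone (C1 isopropenyl ketone; C10 cyclobutanone; C3 OTBS; C6 OTBDPS)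
Conditions: Dess–Martin periodinane, NaHCO3, CH2Cl2, 0 °C
Reagents that add atoms: none
Why: Dess–Martin oxidation under buffered conditions merges both C1 epimers into one enone without eliminating the β-silyloxy group.

Step 17
Reactants: 24 bicyclic keto-enone
Product: 26 tricyclic ketol (seven-membered ring closed; C1 ketone; C11 gem-dimethyl; C10 tertiary OH on the side of the C6–C8 bridge; C3 OTBS; C6 OTBDPS; C8 methylidene), via copper enolate 25 (not isolated)
Conditions: [(Ph3P)CuH]6 (0.4 equiv of hexamer), toluene, −40 °C to rt; aq. NH4Cl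
Reagents that add atoms: none
Why: Reductive aldol cyclisation of a keto-enone: hydride adds to the terminal CH2 of the isopropenyl ketone (isolated ketones and alkenes are inert) and gives the C11 enolate regiospecifically, never the C2 enolate that would expel the C3 silyloxy group; its 7-(enolendo)-exo-trig attack, helped by strain release at the cyclobutanone, can reach only the C4-facing side of C10, which fixes C10.

Step 18
Reactants: 26 tricyclic ketol
Product: 27 tricyclic dihydroxy ketone (free C3 OH; C1 ketone; C10 OH; C6 OTBDPS)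
Conditions: HF·pyridine, pyridine, THF, 0 °C to rt
Reagents that add atoms: none
Why: Fluoride-mediated desilylation in a buffered acidic medium removes the tert-butyldimethylsilyl ether well before the tert-butyldiphenylsilyl ether and gives no alkoxide that could trigger retro-aldol cleavage.

Step 19
Reactants: 27 tricyclic dihydroxy ketone; 28 3-methylbut-2-enal
Product: 30 tricyclic C3 senecioate with free (1R)-hydroxyl trans to the C3 oxygen (C10 OH; C6 OTBDPS), via hemiacetal 29 (not isolated)
Conditions: SmI2 (0.3 equiv), 28 (6 equiv), THF, −10 °C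
Reagents that add atoms: none
Why: Evans–Tishchenko reduction: the C3 hydroxyl adds to the aldehyde and the samarium-bound hemiacetal passes its hydrogen to C1 on the face that carries the C3 oxygen, so one step gives the 1,3-anti (1R) alcohol, tells the two secondary oxygens apart and leaves the senecioate on C3; the C10 hydroxyl lies antiperiplanar to C1 and cannot compete.

Step 20
Reactants: 30 tricyclic C3 senecioate with free C1 hydroxyl; 31 tiglic acid ((2E)-2-methylbut-2-enoic acid)
Product: 33 tricyclic C1 tiglate C3 senecioate (C10 OH; C6 OTBDPS; C8 methylidene), via mixed anhydride 32 (not isolated)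
Conditions: 2,4,6-trichlorobenzoyl chloride, Et3N, toluene, rt; then 30, 4-dimethylaminopyridine, 60 °C
Reagents that add atoms: none
Why: Yamaguchi esterification acylates hindered secondary alcohols and keeps the stable E geometry of the tiglate, while the tertiary C10 hydroxyl stays unreactive.

Step 21
Reactants: 33 tricyclic C1 tiglate C3 senecioate
Product: 35 the C10 O-alkyl S-methyl xanthate of 33, via potassium xanthate 34 (not isolated)
Conditions: KN(SiMe3)2 (1.05 equiv), THF, −78 °C; CS2; MeI, −78 to 0 °C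
Reagents that add atoms: carbon disulfide, S=C=S; iodomethane, CI
Why: Xanthate formation: the hydroxyl is deprotonated faster than either ester, slim CS2 reaches the crowded alkoxide, and the tertiary xanthate is stable because every β-position is a bridgehead or quaternary, so Chugaev elimination is impossible.

Step 22
Reactants: 35 C10 xanthate
Product: 36 deoxygenated tricycle (C10–H; C1 tiglate; C3 senecioate; C6 OTBDPS; C8 methylidene)
Conditions: Bu3SnH (5 equiv), azobisisobutyronitrile (0.2 equiv), toluene, 90 °C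
Reagents that add atoms: none
Why: Barton–McCombie deoxygenation: the thiocarbonyl group captures the stannyl radical far faster than the alkenes do, a high stannane concentration traps the C10 cyclobutyl radical before ring opening, and hydrogen can arrive only from the outer side because C11 is tied to C4 across the inner side, so C10 keeps its configuration.

Step 23
Reactants: 36 deoxygenated tricycle
Product: 37 tricyclic (6S)-alcohol (C1 tiglate; C3 senecioate; C8 methylidene)
Conditions: Bu4NF, AcOH (1:1), THF, rt to 40 °C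
Reagents that add atoms: none
Why: Acetic-acid-buffered fluoride removes the last silyl ether without the basicity that would hydrolyse or shift the two enoate esters.

Step 24
Reactants: 37 tricyclic (6S)-alcohol
Product: 39 target CNP0257816.1 (route numbering 1R,3R,4R,5R,9R,10S; 2,6,6,9-tetramethyl-11-oxotricyclo[5.4.0.0(2,8)]undec-9-ene-3,5-diyl 3-senecioate 5-tiglate), via unconjugated enone 38 (not isolated)
Conditions: Dess–Martin periodinane, NaHCO3, CH2Cl2, 0 °C to rt; aq. Na2S2O3/NaHCO3 wash; then 1,8-diazabicyclo[5.4.0]undec-7-ene (0.2 equiv), CH2Cl2, rt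
Reagents that add atoms: none
Why: Dess–Martin oxidation of the C6 carbinol gives β,γ-unsaturated ketone 38, whose doubly activated C7 protons let the amidine base move the exocyclic alkene into conjugation through the dienolate (C7=C8 and the C8 methyl), while the bridgehead C5–H cannot enolise and no stereocentre is at risk.

Compound list
1 | prenyl acetate | CC(=O)OCC=C(C)C | starting material
2 | (2E)-4-acetoxy-2-methylbut-2-enal | CC(=O)OC/C=C(\C)C=O | intermediate
3 | 3-methylbut-3-en-2-one | CC(=O)C(C)=C | starting material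
4 | 3-methyl-2-(trimethylsilyloxy)buta-1,3-diene | C=C(O[Si](C)(C)C)C(C)=C | intermediate
5 | trichlorosilyl ether of 6 (not isolated) | CC(=O)OC/C=C(\C)[C@H](O[Si](Cl)(Cl)Cl)CC(=O)C(C)=C | intermediate
6 | (2E,4R)-4-hydroxy-3,7-dimethyl-6-oxoocta-2,7-dien-1-yl acetate | CC(=O)OC/C=C(\C)[C@H](O)CC(=O)C(C)=C | intermediate
7 | C3 TBS ether of 6 | CC(=O)OC/C=C(\C)[C@H](O[Si](C)(C)C(C)(C)C)CC(=O)C(C)=C | intermediate
8 | C1 allylic alcohol (C1 epimers) | CC(=O)OC/C=C(\C)[C@H](O[Si](C)(C)C(C)(C)C)CC(O)C(C)=C | intermediate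
9 | C1 TES ether of 8 | CC(=O)OC/C=C(\C)[C@H](O[Si](C)(C)C(C)(C)C)CC(O[Si](CC)(CC)CC)C(C)=C | intermediate
10 | C6 primary allylic alcohol | OC/C=C(\C)[C@H](O[Si](C)(C)C(C)(C)C)CC(O[Si](CC)(CC)CC)C(C)=C | intermediate
11 | C6 enal | O=C/C=C(\C)[C@H](O[Si](C)(C)C(C)(C)C)CC(O[Si](CC)(CC)CC)C(C)=C | intermediate
12 | methyl 3-methylbut-2-enoate | COC(=O)C=C(C)C | starting material
13 | lithium dienolate of 12 (not isolated) | COC(O[Li])=CC(C)=C | intermediate
14 | 1-(tert-butyldimethylsilyloxy)-1-methoxy-3-methylbuta-1,3-diene | COC(O[Si](C)(C)C(C)(C)C)=CC(C)=C | intermediate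
15 | trichlorosilyl ether of 16 (not isolated) | COC(=O)/C=C(\C)C[C@H](O[Si](Cl)(Cl)Cl)/C=C(\C)[C@H](O[Si](C)(C)C(C)(C)C)CC(O[Si](CC)(CC)CC)C(C)=C | intermediate
16 | methyl (2E,5S,6E,8R)-5-hydroxy trienoate | COC(=O)/C=C(\C)C[C@H](O)/C=C(\C)[C@H](O[Si](C)(C)C(C)(C)C)CC(O[Si](CC)(CC)CC)C(C)=C | intermediate
17 | C6 TBDPS ether of 16 | COC(=O)/C=C(\C)C[C@H](O[Si](c1ccccc1)(c1ccccc1)C(C)(C)C)/C=C(\C)[C@H](O[Si](C)(C)C(C)(C)C)CC(O[Si](CC)(CC)CC)C(C)=C | intermediate
18 | trimethylstannyl ester (not isolated) | C[Sn](C)(C)OC(=O)/C=C(\C)C[C@H](O[Si](c1ccccc1)(c1ccccc1)C(C)(C)C)/C=C(\C)[C@H](O[Si](C)(C)C(C)(C)C)CC(O[Si](CC)(CC)CC)C(C)=C | intermediate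
19 | trienoic acid | OC(=O)/C=C(\C)C[C@H](O[Si](c1ccccc1)(c1ccccc1)C(C)(C)C)/C=C(\C)[C@H](O[Si](C)(C)C(C)(C)C)CC(O[Si](CC)(CC)CC)C(C)=C | intermediate
20 | trienoyl chloride (key-step precursor) | ClC(=O)/C=C(\C)C[C@H](O[Si](c1ccccc1)(c1ccccc1)C(C)(C)C)/C=C(\C)[C@H](O[Si](C)(C)C(C)(C)C)CC(O[Si](CC)(CC)CC)C(C)=C | intermediate
21 | vinylketene (not isolated) | O=C=CC(=C)C[C@H](O[Si](c1ccccc1)(c1ccccc1)C(C)(C)C)/C=C(\C)[C@H](O[Si](C)(C)C(C)(C)C)CC(O[Si](CC)(CC)CC)C(C)=C | intermediate
22 | 2-methylidenebicyclo[3.1.1]heptan-6-one (key-step product) | C=C(C)C(O[Si](CC)(CC)CC)C[C@@H](O[Si](C)(C)C(C)(C)C)[C@@]1(C)[C@@H]2[C@@H](O[Si](c3ccccc3)(c3ccccc3)C(C)(C)C)CC(=C)[C@H]1C2=O | intermediate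
23 | bicyclic ketone with free C1 hydroxyl | C=C(C)C(O)C[C@@H](O[Si](C)(C)C(C)(C)C)[C@@]1(C)[C@@H]2[C@@H](O[Si](c3ccccc3)(c3ccccc3)C(C)(C)C)CC(=C)[C@H]1C2=O | intermediate
24 | bicyclic keto-enone | C=C(C)C(=O)C[C@@H](O[Si](C)(C)C(C)(C)C)[C@@]1(C)[C@@H]2[C@@H](O[Si](c3ccccc3)(c3ccccc3)C(C)(C)C)CC(=C)[C@H]1C2=O | intermediate
25 | copper enolate, phosphine ligand omitted (not isolated) | CC(C)=C(O[Cu])C[C@@H](O[Si](C)(C)C(C)(C)C)[C@@]1(C)[C@@H]2[C@@H](O[Si](c3ccccc3)(c3ccccc3)C(C)(C)C)CC(=C)[C@H]1C2=O | intermediate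
26 | tricyclic ketol | O=C1C[C@@H](O[Si](C)(C)C(C)(C)C)[C@@]2(C)[C@@H]3[C@@H](O[Si](c4ccccc4)(c4ccccc4)C(C)(C)C)CC(=C)[C@H]2[C@]3(O)C1(C)C | intermediate
27 | tricyclic dihydroxy ketone | O=C1C[C@@H](O)[C@@]2(C)[C@@H]3[C@@H](O[Si](c4ccccc4)(c4ccccc4)C(C)(C)C)CC(=C)[C@H]2[C@]3(O)C1(C)C | intermediate
28 | 3-methylbut-2-enal | CC(C)=CC=O | starting material
29 | C3 hemiacetal (not isolated) | O=C1C[C@@H](OC(O)C=C(C)C)[C@@]2(C)[C@@H]3[C@@H](O[Si](c4ccccc4)(c4ccccc4)C(C)(C)C)CC(=C)[C@H]2[C@]3(O)C1(C)C | intermediate
30 | C3 senecioate with (1R)-hydroxyl | O[C@@H]1C[C@@H](OC(=O)C=C(C)C)[C@@]2(C)[C@@H]3[C@@H](O[Si](c4ccccc4)(c4ccccc4)C(C)(C)C)CC(=C)[C@H]2[C@]3(O)C1(C)C | intermediate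
31 | tiglic acid | C/C=C(\C)C(=O)O | starting material
32 | tiglic 2,4,6-trichlorobenzoic anhydride (not isolated) | C/C=C(\C)C(=O)OC(=O)c1c(Cl)cc(Cl)cc1Cl | intermediate
33 | C1 tiglate C3 senecioate with C10 hydroxyl | C/C=C(\C)C(=O)O[C@@H]1C[C@@H](OC(=O)C=C(C)C)[C@@]2(C)[C@@H]3[C@@H](O[Si](c4ccccc4)(c4ccccc4)C(C)(C)C)CC(=C)[C@H]2[C@]3(O)C1(C)C | intermediate
34 | potassium C10 xanthate (not isolated) | C/C=C(\C)C(=O)O[C@@H]1C[C@@H](OC(=O)C=C(C)C)[C@@]2(C)[C@@H]3[C@@H](O[Si](c4ccccc4)(c4ccccc4)C(C)(C)C)CC(=C)[C@H]2[C@]3(OC(=S)[S-])C1(C)C.[K+] | intermediate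
35 | C10 S-methyl xanthate | C/C=C(\C)C(=O)O[C@@H]1C[C@@H](OC(=O)C=C(C)C)[C@@]2(C)[C@@H]3[C@@H](O[Si](c4ccccc4)(c4ccccc4)C(C)(C)C)CC(=C)[C@H]2[C@]3(OC(=S)SC)C1(C)C | intermediate
36 | deoxygenated tricycle | C/C=C(\C)C(=O)O[C@@H]1C[C@@H](OC(=O)C=C(C)C)[C@@]2(C)[C@@H]3[C@@H](O[Si](c4ccccc4)(c4ccccc4)C(C)(C)C)CC(=C)[C@H]2[C@@H]3C1(C)C | intermediate
37 | tricyclic (6S)-alcohol | C/C=C(\C)C(=O)O[C@@H]1C[C@@H](OC(=O)C=C(C)C)[C@@]2(C)[C@@H]3[C@@H](O)CC(=C)[C@H]2[C@@H]3C1(C)C | intermediate
38 | β,γ-unsaturated C6 ketone (not isolated) | C/C=C(\C)C(=O)O[C@@H]1C[C@@H](OC(=O)C=C(C)C)[C@@]2(C)[C@@H]3C(=O)CC(=C)[C@H]2[C@@H]3C1(C)C | intermediate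
39 | CNP0257816.1 | C/C=C(\C)C(=O)O[C@@H]1C[C@@H](OC(=O)C=C(C)C)[C@@]2(C)[C@@H]3C(=O)C=C(C)[C@H]2[C@@H]3C1(C)C | target

Total step count: 24. Longest linear sequence: 22 steps (1 to 39 through steps 1, 3–8 and 10–24).

Steps most likely to fail

Step 14. The reacting alkene is flanked by two silyloxy-bearing carbons, so it is more hindered and less nucleophilic than in the simple terpenoid cases. Dimerisation or re-protonation of the ketene may then outrun ring closure. The fallback sets out from 20, returns at 22, and replaces the ketene by the more electrophilic, non-dimerising keteniminium ion. Aminolysis of 20 with pyrrolidine would give the pyrrolidine amide F1. Treatment with (CF3SO2)2O and 2,4,6-collidine in refluxing 1,2-dichloroethane would convert it into the vinylketeniminium triflate F2. This should close the same two bonds to give the cyclobutaniminium triflate F3, and aqueous NaHCO3 would hydrolyse that salt to 22.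

Step 17. C11 must approach C10 past C3 and two fully substituted carbons must be joined, so the mild copper enolate may simply be protonated on work-up without closing the ring. The fallback sets out from 24, returns at 26, and makes a more oxophilic and more reactive enolate by a Reformatsky-type route. 1,4-Hydrosilylation with Et3SiH and RhCl(PPh3)3 (THF, 50 °C) would give the tetrasubstituted triethylsilyl enol ether F4. N-Bromosuccinimide (THF, −78 °C), which reacts with the enol ether far faster than with the exocyclic alkene, would give the tertiary α-bromo ketone F5. SmI2 (2.2 equiv, THF, −78 °C to rt) would reduce it to the trivalent samarium enolate F6, a type of enolate known to close seven- and eight-membered rings, and this should add to C10 to give 26.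

Step 19. Hemiacetal formation between a neopentyl alcohol and a conjugated aldehyde may be too unfavourable for the hydride transfer, and the Lewis-acidic samarium alkoxides might start retro-aldol opening of the C10–C11 bond. The fallback sets out from 27, returns at 30, and separates acylation from reduction. 3-Methylbut-2-enoyl chloride with pyridine and 4-dimethylaminopyridine (CH2Cl2, 0 °C) would acylate the only reactive hydroxyl and give the C3 senecioyloxy ketone F7. A Corey–Bakshi–Shibata reduction with (S)-1-methyl-3,3-diphenyltetrahydro-1H,3H-pyrrolo[1,2-c][1,3,2]oxazaborole and catecholborane (toluene, −78 °C) would then set 1R under reagent control. Quaternary C11 acts as the large flank and C2H2 as the small flank of the ketone.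

Further compounds
F1 | step 14 | pyrrolidine amide of acid 19 | O=C(N1CCCC1)/C=C(\C)C[C@H](O[Si](c1ccccc1)(c1ccccc1)C(C)(C)C)/C=C(\C)[C@H](O[Si](C)(C)C(C)(C)C)CC(O[Si](CC)(CC)CC)C(C)=C
F2 | step 14 | vinylketeniminium triflate | C=C(C=C=[N+]1CCCC1)C[C@H](O[Si](c1ccccc1)(c1ccccc1)C(C)(C)C)/C=C(\C)[C@H](O[Si](C)(C)C(C)(C)C)CC(O[Si](CC)(CC)CC)C(C)=C.[O-]S(=O)(=O)C(F)(F)F
F3 | step 14 | cyclobutaniminium triflate | C=C(C)C(O[Si](CC)(CC)CC)C[C@@H](O[Si](C)(C)C(C)(C)C)[C@@]1(C)[C@@H]2[C@@H](O[Si](c3ccccc3)(c3ccccc3)C(C)(C)C)CC(=C)[C@H]1C2=[N+]1CCCC1.[O-]S(=O)(=O)C(F)(F)F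
F4 | step 17 | tetrasubstituted triethylsilyl enol ether | CC(C)=C(O[Si](CC)(CC)CC)C[C@@H](O[Si](C)(C)C(C)(C)C)[C@@]1(C)[C@@H]2[C@@H](O[Si](c3ccccc3)(c3ccccc3)C(C)(C)C)CC(=C)[C@H]1C2=O
F5 | step 17 | tertiary α-bromo ketone | CC(C)(Br)C(=O)C[C@@H](O[Si](C)(C)C(C)(C)C)[C@@]1(C)[C@@H]2[C@@H](O[Si](c3ccccc3)(c3ccccc3)C(C)(C)C)CC(=C)[C@H]1C2=O
F6 | step 17 | samarium enolate | CC(C)=C(O[Sm](I)I)C[C@@H](O[Si](C)(C)C(C)(C)C)[C@@]1(C)[C@@H]2[C@@H](O[Si](c3ccccc3)(c3ccccc3)C(C)(C)C)CC(=C)[C@H]1C2=O
F7 | step 19 | C3 senecioyloxy ketone | O=C1C[C@@H](OC(=O)C=C(C)C)[C@@]2(C)[C@@H]3[C@@H](O[Si](c4ccccc4)(c4ccccc4)C(C)(C)C)CC(=C)[C@H]2[C@]3(O)C1(C)C
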